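All constants are made up; the rest is arithmetic.

I decide to count turnovers before I reckon any yield: a count is a first-order rate constant multiplied by the hours it has to act, so it says how many lifetimes a species gets in the flask.

the same everywhere: starting material 20 mM; reagent 4.00 equiv; protic impurity 1.00 mM; time 15 h

| run | remark | temperature |
|---|---|---|
| larch | at 50 °C until 10 h, from then on at 90 °C |  |
| cedar |  | 50 °C |
| birch |  | 90 °C |
| alder |  | 70 °C |

- the best flask by amount of target, in percent of the starting material charged; "all alike" if 1.5 percentage points covers them all (larch / cedar / birch / alder / all alike)
- amount of target at the end, in percent of the starting material charged, larch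
- amount of target at the end, in percent of the starting material charged, cedar
- amount of target at the end, in percent of the starting material charged, birch
- amount of target at the end, in percent of the starting material charged, alder

- constants are those at 90 °C; use the activation energies and enthalpies for any other temperature

    starting material + protic impurity → quenched substrate (k1 = 94.6 /M/h, Ea1 = 58.0 kJ/mol)
    starting material + reagent ⇌ isomer of the product (K2 = 30.9 /M, k2 = 2.84 /M/h, Ea2 = 68.0 kJ/mol, ΔH2 = −33.0 kJ/mol)
    starting material + reagent ⇌ target (K3 = 140 /M, k3 = 5.25 /M/h, Ea3 = 69.0 kJ/mol, ΔH3 = −40.0 kJ/mol)
    reagent ⇌ dormant form (K4 = 0.47, k4 = 0.00451 /h, Ea4 = 115 kJ/mol, ΔH4 = 30.0 kJ/mol)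
    (constants at 90 °C)

The four flasks have the same charge and differ in temperature history. Starting material adds reagent reversibly to give target or isomer, the protic impurity quenches starting material, and reagent slips slowly into its dormant form. The impurity amounts to 5.00 % of the starting material, so the addition can use 95.0 % of the charge once the impurity has reacted.

The reagent stands at 4.00 equiv, so I treat the addition as pseudo-first-order in starting material. In birch the forward count over 15 h is 9.71. The target step is slower by a factor of 17 in cedar, and the isomer step has nearly the same activation energy, so cedar's forward count is about 0.574, far behind birch's.

In birch the forward steps send 64.9 % of the adding material to target, which would make 61.7 % of the charge if every molecule added once and stayed. But the isomer returns, with the forward constant divided by the equilibrium constant, 0.0919 /h in birch. Over 15 h that makes 1.38, and I carry this: the return count, the lifetimes an isomer gets at 90 °C. Target returns more slowly in birch, 0.562 lifetimes, and the equilibrium constants favour it, so returned isomer should feed target.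

Larch is hot for its last 5.00 h, so its return count is 0.460, and I ignore its cold hours. I commit to birch above 61.7 %, to larch below birch, and to cedar far behind. I place alder between cedar and birch without a count.

The forecast names birch as best, with 60 % in larch, 26 % in cedar, 66 % in birch and 56 % in alder, holding that reversibility “lets the isomer drain towards the favoured target”.

The simulation gives birch as best, with 57.3 % in larch, 26.1 % in cedar, 64.8 % in birch and 54.2 % in alder.

The main reason birch's target stays short of the charge is the isomer step: with that step struck out both ways, birch's target rises from 64.8 % to 84.6 %. Part of that loss is won back, since with the backward run from isomer struck out, birch's target falls to 49.6 %. So a return count of 1.38 is worth 15 percentage points in birch, which ends with 3.08 target per isomer. Larch's return count of 0.460 is a third of birch's, and larch ends with 2.23 target per isomer, holding 25.7 % as isomer. Left until 150 h, larch reaches 69.0 % target.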